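**Strategy.** The pyran ring on ring A (the phloroglucinol-derived benzoate ring) is cut at C2–C3 and C4–C4a, leaving an aryl ether oxygen that carries a C(CH3)2 radical and a two-carbon acceptor. The key step, a photoredox decarboxylative radical (4+2) annulation, makes both bonds at once: the tertiary α-aryloxy radical from a redox-active ester adds to phenyl vinyl sulfone and the adduct radical closes on the ortho carbon. It exploits the twofold symmetry of the 4-alkoxy-2,6-dihydroxybenzoate precursor, whose two ring A carbons ortho to the ether oxygen are identical and electron-rich. Carboxyl and sulfonyl are traceless activators; sulfinate loss later gives the C3=C4 alkene. A bromoquinone supplies ring B and a Claisen rearrangement the prenyl group.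

Key step: step 5

Assumption: the benzodioxinone starting material and the tert-butyl 1,1-dimethylallyl carbonate are taken as catalogue compounds (each is otherwise one routine step from 2,4,6-trihydroxybenzoic acid with acetone/TFA/TFAA, or from 2-methylbut-3-en-2-ol with Boc2O).

Numbering: each benzopyran uses chromene numbering (O1, C2, C3, C4, C4a, C5–C8, C8a). Ring A is the benzoate-derived ring, ring B the quinone-derived ring.

Step 1
Reactants: 1 5,7-dihydroxy-2,2-dimethyl-4H-1,3-benzodioxin-4-one; 2 tert-butyl 2-bromo-2-methylpropanoate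
Product: 3 tert-butyl 2-[(5-hydroxy-2,2-dimethyl-4-oxo-4H-1,3-benzodioxin-7-yl)oxy]-2-methylpropanoate
Conditions: K2CO3, DMF, 70 °C
Reagents that add atoms: none
Why: Fibrate-type Williamson O-alkylation with a tertiary α-bromo ester takes place at the 7-OH, the only phenol not locked in a hydrogen bond to the lactone carbonyl and the most acidic one (para to the carbonyl).

Step 2
Reactants: 3 tert-butyl 2-[(5-hydroxy-2,2-dimethyl-4-oxo-4H-1,3-benzodioxin-7-yl)oxy]-2-methylpropanoate
Product: 4 2,2,2-trifluoroethyl 4-[(1-tert-butoxy-2-methyl-1-oxopropan-2-yl)oxy]-2,6-dihydroxybenzoate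
Conditions: CF3CH2OH, K2CO3 (0.3 equiv), 60 °C
Reagents that add atoms: 2,2,2-trifluoroethanol, OCC(F)(F)F
Why: Base-catalysed alcoholysis of the salicylate acetonide (benzodioxinone ring opening with loss of acetone) gives the moderately activated trifluoroethyl ester needed later for lactonisation and makes the two carbons ortho to the ether oxygen equivalent.

Step 3
Reactants: 4 2,2,2-trifluoroethyl 4-[(1-tert-butoxy-2-methyl-1-oxopropan-2-yl)oxy]-2,6-dihydroxybenzoate
Product: 5 2-{3,5-dihydroxy-4-[(2,2,2-trifluoroethoxy)carbonyl]phenoxy}-2-methylpropanoic acid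
Conditions: TFA, CH2Cl2, rt
Reagents that add atoms: none
Why: Acidolysis of the tert-butyl ester (E1 loss of isobutene) frees the aliphatic acid while the trifluoroethyl ester, the tertiary aryl ether and the phenols are inert to TFA.

Step 4
Reactants: 5 2-{3,5-dihydroxy-4-[(2,2,2-trifluoroethoxy)carbonyl]phenoxy}-2-methylpropanoic acid
Product: 6 1,3-dioxoisoindolin-2-yl 2-{3,5-dihydroxy-4-[(2,2,2-trifluoroethoxy)carbonyl]phenoxy}-2-methylpropanoate
Conditions: N-hydroxyphthalimide, DIC, DMAP (cat.), CH2Cl2, 0 °C to rt
Reagents that add atoms: N-hydroxyphthalimide, O=C1N(O)C(=O)c2ccccc12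
Why: Carbodiimide (Steglich-type) esterification with N-hydroxyphthalimide gives the redox-active ester, because the N-hydroxy imide is far more nucleophilic than the two hindered, hydrogen-bonded phenols.

Step 5
Reactants: 6 1,3-dioxoisoindolin-2-yl 2-{3,5-dihydroxy-4-[(2,2,2-trifluoroethoxy)carbonyl]phenoxy}-2-methylpropanoate; 7 phenyl vinyl sulfone
Product: 8 (±)-2,2,2-trifluoroethyl 5,7-dihydroxy-2,2-dimethyl-4-(phenylsulfonyl)chromane-6-carboxylate
Conditions: fac-Ir(ppy)3 (1 mol %), 7 (3 equiv), MeCN, 450 nm LEDs, rt
Reagents that add atoms: none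
Why: The excited iridium catalyst reduces the N-(acyloxy)phthalimide, which loses phthalimide anion and CO2 to give the tertiary α-aryloxy radical at the future C2; this nucleophilic radical adds to the CH2 terminus of the electron-poor vinyl sulfone (C2–C3 bond) and the resulting electrophilic α-sulfonyl radical attacks the ortho carbon of ring A (C4–C4a bond). The cyclohexadienyl radical is then oxidised by the tetravalent iridium species and deprotonated by phthalimide anion, so the cycle is redox-neutral. The closest known reaction type is the photoredox decarboxylative radical (4+2) annulation of redox-active esters with acceptor alkenes (Giese addition followed by homolytic aromatic substitution), as used for chromans and, with α-amino radicals, for tetrahydroquinolines. The pyran ring closes by ortho homolytic aromatic substitution, a 6-exo-trig attack counted on the C4a=C5 π-bond of the arene. The new stereocentre C4 forms as a racemate under no control and is erased in step 7. The step needs site selectivity between the two ortho carbons, which the twofold symmetry of 6 makes identical, and radical chemoselectivity, which polarity matching secures (nucleophilic radical with acceptor alkene, electrophilic radical with the phloroglucinol-type arene).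

Step 6
Reactants: 8 (±)-2,2,2-trifluoroethyl 5,7-dihydroxy-2,2-dimethyl-4-(phenylsulfonyl)chromane-6-carboxylate; 9 tert-butyl 2-methylbut-3-en-2-yl carbonate
Product: 10 (±)-2,2,2-trifluoroethyl 5-hydroxy-2,2-dimethyl-7-[(2-methylbut-3-en-2-yl)oxy]-4-(phenylsulfonyl)chromane-6-carboxylate
Conditions: Pd(PPh3)4 (5 mol %), THF, 0 °C to rt
Reagents that add atoms: none
Why: Tsuji–Trost O-allylation: decarboxylative ionisation of 9 gives a 1,1-dimethylallyl–palladium complex that a phenoxide attacks at its tertiary terminus, and only the 7-OH (next to H-8) is accessible, the 5-OH being shielded by the peri phenylsulfonyl group.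

Step 7
Reactants: 10 (±)-2,2,2-trifluoroethyl 5-hydroxy-2,2-dimethyl-7-[(2-methylbut-3-en-2-yl)oxy]-4-(phenylsulfonyl)chromane-6-carboxylate
Product: 11 2,2,2-trifluoroethyl 5-hydroxy-2,2-dimethyl-7-[(2-methylbut-3-en-2-yl)oxy]-2H-chromene-6-carboxylate
Conditions: DBU, MeCN, 40 °C
Reagents that add atoms: none
Why: Base-induced 1,4-elimination of benzenesulfinate through the ortho-quinone methide of the 5-phenoxide, followed by loss of H-3, gives the conjugated 2H-chromene, and the alkene can only form between C3 and C4 because C4a has no hydrogen.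

Step 8
Reactants: 12 2,5-dimethoxyphenol
Product: 13 4-bromo-2,5-dimethoxyphenol
Conditions: NBS, MeCN, 0 °C
Reagents that add atoms: N-bromosuccinimide, O=C1CCC(=O)N1Br
Why: Electrophilic aromatic bromination with NBS goes para to the free hydroxyl group and ortho to the 5-methoxy group, the most activated open position.

Step 9
Reactants: 13 4-bromo-2,5-dimethoxyphenol; 14 3-methylbut-2-enal
Product: 15 6-bromo-5,8-dimethoxy-2,2-dimethyl-2H-chromene
Conditions: PhB(OH)2, AcOH, toluene, reflux (Dean–Stark)
Reagents that add atoms: none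
Why: Phenylboronic acid-mediated ortho-alkylation of the phenol with the enal gives an ortho-quinone methide that closes by oxa-6π electrocyclisation, and C6 of 13 is the only free ortho position.

Step 10
Reactants: 15 6-bromo-5,8-dimethoxy-2,2-dimethyl-2H-chromene
Product: 16 6-bromo-2,2-dimethyl-2H-chromene-5,8-dione
Conditions: (NH4)2Ce(NO3)6, MeCN/H2O, 0 °C
Reagents that add atoms: water, O
Why: Oxidative demethylation of the para-dimethoxyarene by tetravalent cerium gives the para-quinone with both carbonyl oxygens taken from water, under conditions that leave the aryl bromide and the chromene alkene intact.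

Step 11
Reactants: 11 2,2,2-trifluoroethyl 5-hydroxy-2,2-dimethyl-7-[(2-methylbut-3-en-2-yl)oxy]-2H-chromene-6-carboxylate; 16 6-bromo-2,2-dimethyl-2H-chromene-5,8-dione
Product: 17 2,2,2-trifluoroethyl 5-[(2,2-dimethyl-5,8-dioxo-5,8-dihydro-2H-chromen-6-yl)oxy]-2,2-dimethyl-7-[(2-methylbut-3-en-2-yl)oxy]-2H-chromene-6-carboxylate
Conditions: Cs2CO3, MeCN, 0 °C to rt
Reagents that add atoms: none
Why: Addition–elimination (ipso substitution) of the phenoxide of 11 on the bromoquinone occurs at C6, which carries the leaving group and is the β-carbon of the more electrophilic C8 carbonyl, since the C5 carbonyl is a vinylogous ester of the ring oxygen.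

Step 12
Reactants: 17 2,2,2-trifluoroethyl 5-[(2,2-dimethyl-5,8-dioxo-5,8-dihydro-2H-chromen-6-yl)oxy]-2,2-dimethyl-7-[(2-methylbut-3-en-2-yl)oxy]-2H-chromene-6-carboxylate
Product: 19 depsidone 1,1-dimethylallyl ether (Garcinisidone D skeleton with both pyran rings, H at the future prenyl carbon of ring A and the 1,1-dimethylallyl ether on the ring A oxygen ortho to the lactone carbonyl), via hydroquinone 18 (not isolated)
Conditions: Na2S2O4, THF/H2O, rt; then DBU, toluene, 60 °C
Reagents that add atoms: none
Why: Dithionite reduces the quinone to the hydroquinone, whose 5-OH lies next to the diaryl ether and displaces trifluoroethoxide from the activated ester in a seven-membered lactonisation (intramolecular transesterification), while the para 8-OH cannot reach the ester.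

Step 13
Reactants: 19 depsidone 1,1-dimethylallyl ether
Product: 20 Garcinisidone D
Conditions: toluene, 110 °C (sealed tube)
Reagents that add atoms: none
Why: Thermal aromatic Claisen rearrangement ([3,3]-sigmatropic) of the 1,1-dimethylallyl aryl ether transfers the allyl unit with inversion to the only free ortho carbon as a linear prenyl group, and tautomerisation restores the hydrogen-bonded phenol.

**Compound list**

1 | 5,7-dihydroxy-2,2-dimethyl-4H-1,3-benzodioxin-4-one | CC1(C)OC(=O)c2c(O)cc(O)cc2O1 | starting material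
2 | tert-butyl 2-bromo-2-methylpropanoate | CC(C)(Br)C(=O)OC(C)(C)C | starting material
3 | tert-butyl 2-[(5-hydroxy-2,2-dimethyl-4-oxo-4H-1,3-benzodioxin-7-yl)oxy]-2-methylpropanoate | CC1(C)OC(=O)c2c(O)cc(OC(C)(C)C(=O)OC(C)(C)C)cc2O1 | intermediate
4 | 2,2,2-trifluoroethyl 4-[(1-tert-butoxy-2-methyl-1-oxopropan-2-yl)oxy]-2,6-dihydroxybenzoate | O=C(OCC(F)(F)F)c1c(O)cc(OC(C)(C)C(=O)OC(C)(C)C)cc1O | intermediate
5 | 2-{3,5-dihydroxy-4-[(2,2,2-trifluoroethoxy)carbonyl]phenoxy}-2-methylpropanoic acid | O=C(OCC(F)(F)F)c1c(O)cc(OC(C)(C)C(=O)O)cc1O | intermediate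
6 | 1,3-dioxoisoindolin-2-yl 2-{3,5-dihydroxy-4-[(2,2,2-trifluoroethoxy)carbonyl]phenoxy}-2-methylpropanoate | O=C(OCC(F)(F)F)c1c(O)cc(OC(C)(C)C(=O)ON2C(=O)c3ccccc3C2=O)cc1O | intermediate
7 | phenyl vinyl sulfone | C=CS(=O)(=O)c1ccccc1 | starting material
8 | (±)-2,2,2-trifluoroethyl 5,7-dihydroxy-2,2-dimethyl-4-(phenylsulfonyl)chromane-6-carboxylate (racemic at C4) | FC(F)(F)COC(=O)c1c(O)cc2c(c1O)C(S(=O)(=O)c1ccccc1)CC(C)(C)O2 | intermediate
9 | tert-butyl 2-methylbut-3-en-2-yl carbonate | CC(C)(C=C)OC(=O)OC(C)(C)C | starting material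
10 | (±)-2,2,2-trifluoroethyl 5-hydroxy-2,2-dimethyl-7-[(2-methylbut-3-en-2-yl)oxy]-4-(phenylsulfonyl)chromane-6-carboxylate (racemic at C4) | FC(F)(F)COC(=O)c1c(OC(C)(C)C=C)cc2c(c1O)C(S(=O)(=O)c1ccccc1)CC(C)(C)O2 | intermediate
11 | 2,2,2-trifluoroethyl 5-hydroxy-2,2-dimethyl-7-[(2-methylbut-3-en-2-yl)oxy]-2H-chromene-6-carboxylate | FC(F)(F)COC(=O)c1c(OC(C)(C)C=C)cc2c(c1O)C=CC(C)(C)O2 | intermediate
12 | 2,5-dimethoxyphenol | Oc1cc(OC)ccc1OC | starting material
13 | 4-bromo-2,5-dimethoxyphenol | Oc1cc(OC)c(Br)cc1OC | intermediate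
14 | 3-methylbut-2-enal | CC(C)=CC=O | starting material
15 | 6-bromo-5,8-dimethoxy-2,2-dimethyl-2H-chromene | CC1(C)C=Cc2c(OC)c(Br)cc(OC)c2O1 | intermediate
16 | 6-bromo-2,2-dimethyl-2H-chromene-5,8-dione | CC1(C)C=CC2=C(O1)C(=O)C=C(Br)C2=O | intermediate
17 | 2,2,2-trifluoroethyl 5-[(2,2-dimethyl-5,8-dioxo-5,8-dihydro-2H-chromen-6-yl)oxy]-2,2-dimethyl-7-[(2-methylbut-3-en-2-yl)oxy]-2H-chromene-6-carboxylate | FC(F)(F)COC(=O)c1c(OC(C)(C)C=C)cc2c(c1OC1=CC(=O)C3=C(C=CC(C)(C)O3)C1=O)C=CC(C)(C)O2 | intermediate
18 | 2,2,2-trifluoroethyl 5-[(5,8-dihydroxy-2,2-dimethyl-2H-chromen-6-yl)oxy]-2,2-dimethyl-7-[(2-methylbut-3-en-2-yl)oxy]-2H-chromene-6-carboxylate (hydroquinone, not isolated) | FC(F)(F)COC(=O)c1c(OC(C)(C)C=C)cc2c(c1Oc1cc(O)c3OC(C)(C)C=Cc3c1O)C=CC(C)(C)O2 | intermediate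
19 | depsidone 1,1-dimethylallyl ether (de-prenyl Garcinisidone D carrying O–C(CH3)2CH=CH2 on the ring A oxygen ortho to the lactone carbonyl) | C=CC(C)(C)Oc1cc3OC(C)(C)C=Cc3c4Oc5cc(O)c6OC(C)(C)C=Cc6c5OC(=O)c14 | intermediate
20 | Garcinisidone D | CC(C)=CCc1c(O)c2c(c3c1OC(C)(C)C=C3)Oc1cc(O)c3c(c1OC2=O)C=CC(C)(C)O3 | target

**Step count and risks**

Total steps: 13. Longest linear sequence: 10 steps (steps 1–7, then 11–13, from compound 1); the ring B branch (steps 8–10) joins at step 11.

Steps most likely to fail:

Step 5 (key annulation). The adduct α-sulfonyl radical may be reduced or may oligomerise with further vinyl sulfone before it closes on the arene, or the cyclohexadienyl radical may not be reoxidised efficiently. Fallback, the classical propargyl ether route from 1: O-alkylation of the 7-OH with 3-chloro-3-methylbut-1-yne (CuCl2 cat., DBU, MeCN, 0 °C) would give the 1,1-dimethylpropargyl ether F1. Alcoholysis with CF3CH2OH/K2CO3 would give the symmetric trifluoroethyl ester F2. Heating in xylene at 140 °C would bring about propargyl Claisen rearrangement, [1,5]-H shift and oxa-6π electrocyclisation to the chromene diol F3, again without a regiochemical question because the two ortho carbons are identical. Pd(PPh3)4-catalysed 1,1-dimethylallylation of the less hindered 7-OH with 9 would then rejoin the route at 11.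

Step 6 (site-selective 1,1-dimethylallylation). The hydrogen-bonded phenol may react too slowly with the allylpalladium electrophile, and forcing the reaction may erode discrimination between the two phenols or start premature sulfinate loss. Fallback from 8: alkylation with 3-chloro-3-methylbut-1-yne under CuCl2/DBU at 0 °C (copper acetylide-assisted ionisation, a more reactive and strongly size-sensitive electrophile) would give the 7-O-(1,1-dimethylpropargyl) ether F4. Semihydrogenation with H2 over Pd/CaCO3 poisoned with Pb(OAc)2 and quinoline in EtOAc would return to 10.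

Step 11 (diaryl ether formation). Electron transfer from the hindered phenoxide to the quinone, or attack at the unsubstituted quinone carbon, may compete with ipso substitution. Fallback from 11 and 15, forming the ether before the quinone: Ullmann-type coupling of 11 with aryl bromide 15 (CuI, picolinic acid, K3PO4, DMSO, 80 °C) would give the diaryl ether F5. Oxidative demethylation with (NH4)2Ce(NO3)6 in MeCN/H2O would return to 17.

Further compounds
F1 | step 5 | 5-hydroxy-2,2-dimethyl-7-[(2-methylbut-3-yn-2-yl)oxy]-4H-1,3-benzodioxin-4-one | CC1(C)OC(=O)c2c(O)cc(OC(C)(C)C#C)cc2O1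
F2 | step 5 | 2,2,2-trifluoroethyl 2,6-dihydroxy-4-[(2-methylbut-3-yn-2-yl)oxy]benzoate | O=C(OCC(F)(F)F)c1c(O)cc(OC(C)(C)C#C)cc1O
F3 | step 5 | 2,2,2-trifluoroethyl 5,7-dihydroxy-2,2-dimethyl-2H-chromene-6-carboxylate | O=C(OCC(F)(F)F)c1c(O)cc2OC(C)(C)C=Cc2c1O
F4 | step 6 | (±)-2,2,2-trifluoroethyl 5-hydroxy-2,2-dimethyl-7-[(2-methylbut-3-yn-2-yl)oxy]-4-(phenylsulfonyl)chromane-6-carboxylate | FC(F)(F)COC(=O)c1c(OC(C)(C)C#C)cc2c(c1O)C(S(=O)(=O)c1ccccc1)CC(C)(C)O2
F5 | step 11 | 2,2,2-trifluoroethyl 5-[(5,8-dimethoxy-2,2-dimethyl-2H-chromen-6-yl)oxy]-2,2-dimethyl-7-[(2-methylbut-3-en-2-yl)oxy]-2H-chromene-6-carboxylate | FC(F)(F)COC(=O)c1c(OC(C)(C)C=C)cc2c(c1Oc1cc(OC)c3OC(C)(C)C=Cc3c1OC)C=CC(C)(C)O2
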